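**Retrosynthetic overview**
1. Side chain: pyrylium tetrafluoroborate 1 + MeLi → 2-methyl-2H-pyran 2 → (2Z,4E)-hexa-2,4-dienal 3 → (2Z,4E)-hexa-2,4-dienoic acid 4. The Z-enoate is cut back to an aromatic cation plus a methyl anion.
2. 4 → epoxy acid 5 by catalyst-controlled epoxidation of the distal E-alkene only. The oxirane is the only ring made in the synthesis and is formed before the fragments are joined.
3. Core: hydroquinone 6 → bromanil 7 → bis(benzyloxy)dibromoquinone 8. Two aryl–aryl disconnections (Suzuki) to boronic acid 9 give terphenylquinone 10; hydrogenolysis through tetraol 11 and re-oxidation give dihydroxyquinone 12.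
4. Union, two esters at a time: 12 + two 5 → bis(acyloxy)quinone 13 (ester C–O bonds at the quinone level); reduction to hydroquinone 14 + two 5 → silyl-protected tetraester 15; Si–O cleavage gives target 16.
5. Ring order: the three benzene rings are bought and only joined (central ring from 6, outer rings from 9). The pyrylium ring is opened, the oxirane is closed on the C6 acid, and the acid is then attached in two double acylations.

Assumption: the L-fructose-derived enantiomer of the Shi ketone (ent-Shi ketone, made from L-sorbose), 1 and 9 are taken as purchasable; the target is read from the SMILES as the all-(2Z), all-(4S,5S) tetraester with free 4,4''-phenols.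

**Step 1**
Reactants: 1 pyrylium tetrafluoroborate
Product: 4 (2Z,4E)-hexa-2,4-dienoic acid, via 2-methyl-2H-pyran 2 (not isolated), via (2Z,4E)-hexa-2,4-dienal 3 (not isolated)
Conditions: MeLi (1.05 equiv), THF, −78 → 0 °C; then t-BuOH, 2-methyl-2-butene, NaClO2, NaH2PO4, H2O, 0 °C; acid/base extraction
Reagents that add atoms: methyllithium, [Li]C; sodium chlorite, [Na+].[O-]Cl=O
Why: MeLi attacks the aromatic oxonium at C2 (dearomatisation) and the resulting 2H-pyran undergoes thermal 6π retro-oxa-electrocyclic ring opening below 0 °C, in which the ring cis-alkene becomes the 2Z alkene and the methyl group rotates outward to give the 4E alkene, after which a buffered Pinnick oxidation in the same pot converts the labile Z,E-dienal into the acid without touching either alkene.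

**Step 2**
Reactants: 4 (2Z,4E)-hexa-2,4-dienoic acid
Product: 5 (2Z)-3-[(2S,3S)-3-methyloxiran-2-yl]prop-2-enoic acid [(2Z,4S,5S)-4,5-epoxyhex-2-enoic acid]
Conditions: ent-Shi ketone (30 mol %), Oxone (2KHSO5·KHSO4·K2SO4), K2CO3, Bu4NHSO4, MeCN/DMM/aq. Na2B4O7–Na2EDTA buffer (pH 10.5), −5 °C; then citric acid to pH 4, 0 °C, cold EtOAc extraction; kept as a −20 °C solution and made in two batches, one for each acylation
Reagents that add atoms: potassium peroxymonosulfate (from Oxone), [K+].[O-]S(=O)(=O)OO
Why: Shi asymmetric epoxidation, in which the electrophilic chiral dioxirane reacts only at the electron-richer distal trans-C4=C5 alkene (C2=C3 is deactivated by the carboxylate) through the spiro transition state, the L-fructose-derived ketone delivering oxygen to the face that gives the (4S,5S)-trans-epoxide (the D-fructose ketone gives R,R on trans-alkenes), so both stereocentres are set here; distal-selective dioxirane epoxidation of sorbate salts in water and Shi monoepoxidation of dienoate esters are the closest precedents.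

**Step 3**
Reactants: 6 hydroquinone
Product: 7 bromanil (2,3,5,6-tetrabromocyclohexa-2,5-diene-1,4-dione)
Conditions: Br2 (4.2 equiv), AcOH, 20 → 60 °C; then conc. HNO3, 60 °C
Reagents that add atoms: bromine, BrBr
Why: Fourfold electrophilic aromatic bromination of the electron-rich ring followed by oxidation of tetrabromohydroquinone to the quinone (oxidative dearomatisation) is the classical bromanil preparation.

**Step 4**
Reactants: 7 bromanil
Product: 8 2,5-bis(benzyloxy)-3,6-dibromocyclohexa-2,5-diene-1,4-dione
Conditions: BnONa (1.0 M in BnOH, 2.1 equiv), THF, −20 → 0 °C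
Reagents that add atoms: sodium benzyloxide, [Na+].[O-]Cc1ccccc1
Why: Two addition–elimination events (vinylogous acyl substitution), where the first alkoxy group deactivates its own carbonyl partner as a vinylogous ester so that the second alkoxide enters para, giving the 2,5-dialkoxy-3,6-dihalo pattern exactly as in the chloranil/methoxide reaction.

**Step 5**
Reactants: 8 2,5-bis(benzyloxy)-3,6-dibromocyclohexa-2,5-diene-1,4-dione; 9 {4-[(tert-butyldimethylsilyl)oxy]phenyl}boronic acid (2.4 equiv)
Product: 10 2,5-bis(benzyloxy)-3,6-bis{4-[(tert-butyldimethylsilyl)oxy]phenyl}cyclohexa-2,5-diene-1,4-dione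
Conditions: Pd(dppf)Cl2 (5 mol %), K3PO4, 1,4-dioxane, 85 °C
Reagents that add atoms: none
Why: Double Suzuki–Miyaura coupling at the two vinylogous acyl bromide carbons (fast oxidative addition to zerovalent palladium), precedented on 2,5-dibromo-3,6-dimethoxybenzoquinone, with nearly anhydrous phosphate keeping the aryl silyl ethers and the vinylogous benzyl esters intact.

**Step 6**
Reactants: 10 2,5-bis(benzyloxy)-3,6-bis{4-[(tert-butyldimethylsilyl)oxy]phenyl}cyclohexa-2,5-diene-1,4-dione
Product: 12 2,5-dihydroxy-3,6-bis{4-[(tert-butyldimethylsilyl)oxy]phenyl}cyclohexa-2,5-diene-1,4-dione, via 3,6-bis[4-(TBSO)phenyl]benzene-1,2,4,5-tetraol 11 (not isolated)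
Conditions: H2 (1 atm), Pd/C, THF, 20 °C; filter through Celite; then air (O2), EtOAc, 20 °C; crystallise
Reagents that add atoms: none
Why: Catalytic hydrogenation reduces the quinone and hydrogenolyses both vinylogous benzyl esters to the leuco tetraol, which autoxidises in air to the stable 2,5-dihydroxyquinone (the leucoatromentin → atromentin behaviour), so the four ring oxygens are sorted into two enolic hydroxyls and two carbonyls and no stereocentre is involved.

**Step 7**
Reactants: 12 2,5-dihydroxy-3,6-bis{4-[(tert-butyldimethylsilyl)oxy]phenyl}cyclohexa-2,5-diene-1,4-dione; 5 (2Z)-3-[(2S,3S)-3-methyloxiran-2-yl]prop-2-enoic acid (2.4 equiv)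
Product: 13 2,5-bis{4-[(tert-butyldimethylsilyl)oxy]phenyl}-3,6-dioxocyclohexa-1,4-diene-1,4-diyl bis{(2Z)-3-[(2S,3S)-3-methyloxiran-2-yl]prop-2-enoate}
Conditions: DIC (2.6 equiv), DMAP (5 mol %), CH2Cl2, −10 → 0 °C
Reagents that add atoms: none
Why: Steglich-type carbodiimide esterification of the two acidic enolic hydroxyls of the air-stable hydroxyquinone (as in carbodiimide esterification of 2-hydroxy-1,4-naphthoquinone and the classical diacetates of polyporic acid and atromentin) installs exactly two acyl groups with only a small excess of the labile acid, the carbodiimide being kept in excess over the acid so that no free carboxylate remains to cleave the vinylogous anhydride product, and the Z-enoate and the (S,S)-epoxide are not touched at this temperature.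

**Step 8**
Reactants: 13 2,5-bis{4-[(tert-butyldimethylsilyl)oxy]phenyl}-3,6-dioxocyclohexa-1,4-diene-1,4-diyl bis{(2Z)-3-[(2S,3S)-3-methyloxiran-2-yl]prop-2-enoate}; 5 (2Z)-3-[(2S,3S)-3-methyloxiran-2-yl]prop-2-enoic acid (2.4 equiv)
Product: 15 3,6-bis{4-[(tert-butyldimethylsilyl)oxy]phenyl}benzene-1,2,4,5-tetrayl tetrakis{(2Z)-3-[(2S,3S)-3-methyloxiran-2-yl]prop-2-enoate}, via 2,5-bis(acyloxy)-3,6-diarylhydroquinone 14 (not isolated)
Conditions: Na2S2O4 (3 equiv), EtOAc/aq. phosphate buffer (pH 7), 0 °C, 5 min; organic layer dried (Na2SO4) under Ar; then 5, DIC (2.6 equiv), DMAP (0.2 equiv), CH2Cl2/EtOAc, −10 → 0 °C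
Reagents that add atoms: none
Why: Reductive acylation of a quinone, in which brief buffered dithionite treatment reduces only the electron-poor quinone, the air-sensitive hydroquinone diester is acylated twice more by Steglich esterification without isolation, and any O→O acyl migration in 14 is harmless because all four acyl groups are identical; no stereocentre is formed.

**Step 9**
Reactants: 15 3,6-bis{4-[(tert-butyldimethylsilyl)oxy]phenyl}benzene-1,2,4,5-tetrayl tetrakis{(2Z)-3-[(2S,3S)-3-methyloxiran-2-yl]prop-2-enoate}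
Product: 16 3,6-bis(4-hydroxyphenyl)benzene-1,2,4,5-tetrayl tetrakis{(2Z)-3-[(2S,3S)-3-methyloxiran-2-yl]prop-2-enoate} (CNP0249571.1)
Conditions: Bu4NF/AcOH (1:1.2, 2.5 equiv), THF, 0 °C
Reagents that add atoms: none
Why: Fluoride-mediated cleavage of the aryl silyl ethers (the most labile Si–O bonds present), buffered with AcOH so that no phenoxide accumulates, leaves the four aryl esters, the Z-enoates and the vinyl epoxides untouched.

**Compound list**
1 | pyrylium tetrafluoroborate | c1cc[o+]cc1.F[B-](F)(F)F | starting material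
2 | 2-methyl-2H-pyran (racemic, transient) | CC1OC=CC=C1 | intermediate
3 | (2Z,4E)-hexa-2,4-dienal | C/C=C/C=C\C=O | intermediate
4 | (2Z,4E)-hexa-2,4-dienoic acid | C/C=C/C=C\C(=O)O | intermediate
5 | (2Z)-3-[(2S,3S)-3-methyloxiran-2-yl]prop-2-enoic acid | C[C@@H]1O[C@H]1/C=C\C(=O)O | intermediate
6 | hydroquinone | Oc1ccc(O)cc1 | starting material
7 | bromanil (2,3,5,6-tetrabromocyclohexa-2,5-diene-1,4-dione) | O=C1C(Br)=C(Br)C(=O)C(Br)=C1Br | intermediate
8 | 2,5-bis(benzyloxy)-3,6-dibromocyclohexa-2,5-diene-1,4-dione | O=C1C(Br)=C(OCc2ccccc2)C(=O)C(Br)=C1OCc1ccccc1 | intermediate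
9 | {4-[(tert-butyldimethylsilyl)oxy]phenyl}boronic acid | CC(C)(C)[Si](C)(C)Oc1ccc(cc1)B(O)O | starting material
10 | 2,5-bis(benzyloxy)-3,6-bis{4-[(tert-butyldimethylsilyl)oxy]phenyl}cyclohexa-2,5-diene-1,4-dione | O=C1C(c2ccc(O[Si](C)(C)C(C)(C)C)cc2)=C(OCc2ccccc2)C(=O)C(c2ccc(O[Si](C)(C)C(C)(C)C)cc2)=C1OCc1ccccc1 | intermediate
11 | 3,6-bis{4-[(tert-butyldimethylsilyl)oxy]phenyl}benzene-1,2,4,5-tetraol | Oc1c(O)c(-c2ccc(O[Si](C)(C)C(C)(C)C)cc2)c(O)c(O)c1-c1ccc(O[Si](C)(C)C(C)(C)C)cc1 | intermediate
12 | 2,5-dihydroxy-3,6-bis{4-[(tert-butyldimethylsilyl)oxy]phenyl}cyclohexa-2,5-diene-1,4-dione | O=C1C(O)=C(c2ccc(O[Si](C)(C)C(C)(C)C)cc2)C(=O)C(O)=C1c1ccc(O[Si](C)(C)C(C)(C)C)cc1 | intermediate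
13 | 2,5-bis{4-[(tert-butyldimethylsilyl)oxy]phenyl}-3,6-dioxocyclohexa-1,4-diene-1,4-diyl bis{(2Z)-3-[(2S,3S)-3-methyloxiran-2-yl]prop-2-enoate} | O=C1C(OC(=O)/C=C\[C@@H]2O[C@H]2C)=C(c2ccc(O[Si](C)(C)C(C)(C)C)cc2)C(=O)C(OC(=O)/C=C\[C@@H]2O[C@H]2C)=C1c1ccc(O[Si](C)(C)C(C)(C)C)cc1 | intermediate
14 | 3,6-dihydroxy-2,5-bis{4-[(tert-butyldimethylsilyl)oxy]phenyl}benzene-1,4-diyl bis{(2Z)-3-[(2S,3S)-3-methyloxiran-2-yl]prop-2-enoate} | Oc1c(OC(=O)/C=C\[C@@H]2O[C@H]2C)c(-c2ccc(O[Si](C)(C)C(C)(C)C)cc2)c(O)c(OC(=O)/C=C\[C@@H]2O[C@H]2C)c1-c1ccc(O[Si](C)(C)C(C)(C)C)cc1 | intermediate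
15 | 3,6-bis{4-[(tert-butyldimethylsilyl)oxy]phenyl}benzene-1,2,4,5-tetrayl tetrakis{(2Z)-3-[(2S,3S)-3-methyloxiran-2-yl]prop-2-enoate} | C[C@@H]1O[C@H]1/C=C\C(=O)Oc1c(OC(=O)/C=C\[C@@H]2O[C@H]2C)c(-c2ccc(O[Si](C)(C)C(C)(C)C)cc2)c(OC(=O)/C=C\[C@@H]2O[C@H]2C)c(OC(=O)/C=C\[C@@H]2O[C@H]2C)c1-c1ccc(O[Si](C)(C)C(C)(C)C)cc1 | intermediate
16 | 3,6-bis(4-hydroxyphenyl)benzene-1,2,4,5-tetrayl tetrakis{(2Z)-3-[(2S,3S)-3-methyloxiran-2-yl]prop-2-enoate} | C[C@@H]1O[C@H]1/C=C\C(=O)Oc1c(OC(=O)/C=C\[C@@H]2O[C@H]2C)c(-c2ccc(O)cc2)c(OC(=O)/C=C\[C@@H]2O[C@H]2C)c(OC(=O)/C=C\[C@@H]2O[C@H]2C)c1-c1ccc(O)cc1 | target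

**Step count**
Total: 9 steps. Longest linear sequence: 7 steps (6 → 7 → 8 → 10 → 12 → 13 → 15 → 16); the side-chain branch (1 → 4 → 5, 2 steps) feeds steps 7 and 8.

**Three steps most likely to fail, with fallbacks**

Step 2. The risks are low conversion or selectivity with the carboxylate as substrate, and lactonisation of the Z-epoxy acid to a butenolide on acidification. Four acyl groups end up in one molecule, so the acid needs at least 97% ee to avoid diastereomeric tetraesters. The fallback sets out from 4 and comes back at 5. Acid 4 is methylated with TMSCHN2 to methyl (2Z,4E)-hexa-2,4-dienoate F1. The Shi epoxidation with the same L-fructose-derived ketone is run on this ester, the documented substrate class, to give methyl (2Z)-3-[(2S,3S)-3-methyloxiran-2-yl]prop-2-enoate F2. The ester is purified and its ee checked, then saponified with LiOH in THF/H2O at 0 °C and acidified only to pH 4 to give 5.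

Step 7. The risks are that 13 is a vinylogous anhydride: DMAP or any free carboxylate can take the acyl group back, the O-acylisourea can rearrange to the N-acylurea, and 13 may not survive silica. The fallback sets out from 10 and comes back at 15, so it never passes through an acylated quinone. Quinone 10 is hydrogenated to tetraol 11 as in step 6, but the filtrate is kept under argon and all four hydroxyls are acylated in one operation with 5 (at least 8 equiv), DIC and DMAP at −10 to 0 °C to give 15 directly. This is shorter, but it commits a large excess of the labile acid to a single hindered, oxygen-sensitive fourfold acylation in which under-acylated material re-oxidises and is lost, which is why it is held in reserve.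

Step 8. The risks are attack of dithionite or its sulfite by-products on the vinyl epoxides or the aryl enoates, slow acylation of the two flanked hydroxyls, and DMAP-induced Z → E isomerisation of the activated epoxy acid. The fallback sets out from 12 and comes back at 15. Quinone 12 is reduced with Na2S2O4 to tetraol 11 while no epoxide is present, and 11 is acylated with the robust dienoic acid 4 (DIC/DMAP), which can be used in large excess, to give 3,6-bis{4-[(tert-butyldimethylsilyl)oxy]phenyl}benzene-1,2,4,5-tetrayl tetrakis[(2Z,4E)-hexa-2,4-dienoate] F3. The four epoxides are then installed together by Shi epoxidation with the same ketone (stoichiometric per alkene, Oxone, NaHCO3, pH 8, MeCN/DMM/H2O, 0 °C) to give 15. The price is statistical: at 96:4 facial selectivity per alkene about 85% of the material is the all-(S,S) diastereomer, and the rest must be removed by chromatography or crystallisation.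

**Further compounds**
F1 | step 2 | methyl (2Z,4E)-hexa-2,4-dienoate | C/C=C/C=C\C(=O)OC
F2 | step 2 | methyl (2Z)-3-[(2S,3S)-3-methyloxiran-2-yl]prop-2-enoate | C[C@@H]1O[C@H]1/C=C\C(=O)OC
F0 | step 7 | none | none
F3 | step 8 | 3,6-bis{4-[(tert-butyldimethylsilyl)oxy]phenyl}benzene-1,2,4,5-tetrayl tetrakis[(2Z,4E)-hexa-2,4-dienoate] | C/C=C/C=C\C(=O)Oc1c(OC(=O)/C=C\C=C\C)c(-c2ccc(O[Si](C)(C)C(C)(C)C)cc2)c(OC(=O)/C=C\C=C\C)c(OC(=O)/C=C\C=C\C)c1-c1ccc(O[Si](C)(C)C(C)(C)C)cc1
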